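The data were generated by integration with constants of no real substance.

The trap with a solid reagent is to read the split between the two capture products from the weighed equivalents, as if the two nucleophiles shared the substrate in proportion to their charges.

| flask | substrate | second nucleophile | capture agent | solid first nucleophile | remark | time |
|---|---|---|---|---|---|---|
| Wednesday's | 0.20 M | 4 equiv | 4 mM | 0.74 equiv | run made earlier |  |
| Friday's | 0.20 M | 4 equiv | 4 mM | 1.7 equiv | run made earlier |  |
| Monday's | 0.20 M | 6 equiv | 4 mM | 1.1 equiv | run made earlier |  |
| flask | 0.20 M | 4.00 equiv | 4.00 mM | 1.10 equiv |  | 10 d |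

| run | time / d | other capture product / % | target / % |
|---|---|---|---|
| Wednesday's | 1.67 | 29.6 | 3.7 |
| Wednesday's | 3.00 | 45.5 | 7.7 |
| Wednesday's | 5.00 | 60.0 | 7.2 |
| Wednesday's | 6.00 | 65.9 | 12.1 |
| Friday's | 0.833 | 15.9 | 2.4 |
| Friday's | 2.00 | 33.3 | 4.8 |
| Friday's | 4.00 | 54.6 | 9.2 |
| Friday's | 6.00 | 66.2 | 9.0 |
| Monday's | 0.833 | 24.3 | 4.4 |
| Monday's | 2.00 | 44.6 | 5.0 |
| Monday's | 4.00 | 69.1 | 6.8 |
| Monday's | 6.00 | 78.5 | 7.5 |

(scatter of a reading: 1 percentage point)

- share of other capture product in other capture product plus target at 1.0 h
- share of other capture product in other capture product plus target at 15 h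
- share of other capture product in other capture product plus target at 10 d
- which of other capture product and target there is more of at 10 d

- at the start none of the solid first nucleophile is in solution

That bench rule gives Friday's run a share of other capture product of 70.2 %, but its last readings give 88.0 %. From Wednesday's run to Friday's the solid charge rose by a factor of 2.30, yet target at 6.00 d read 12.1 % and then 9.0 %, so we stop counting the solid charge and count the second nucleophile against a fixed opponent. From the last readings of Wednesday's, Friday's and Monday's runs, the charged molarity of second nucleophile times target over other capture product gives 0.147 M, 0.109 M and 0.115 M, with a mean of 0.123 M. We call this mean the competition strength w, a selectivity factor kept in molar units, and it is a reading that carries the scatter of 1 percentage point on target values near 9.0 %.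

With D the charged molarity of second nucleophile, 0.800 M in the flask, the rule, read from runs with substrate at 0.20 M, says the share is D/(D+w), which is 86.6 %, so we put other capture product ahead at 10 d. The flask's solid charge of 1.10 equiv lies between Wednesday's 0.74 equiv and Friday's 1.7 equiv. The border lies in time: 15 h is 0.750 of Friday's first reading time, when the share already read 86.9 %, so we keep the rule there. But 1.0 h is 0.0500 of that time, and with no solid in solution at the start we take the share to begin at 100 %, so we place it between that and 86.6 %.

The forecast gave shares of 96 % at 1.0 h, 89 % at 15 h and 86 % at 10 d with other capture product ahead, holding that “dissolution takes only hours”.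

The flask gives shares of 92.7 % at 1.0 h, 86.6 % at 15 h and 87.0 % at 10 d, with other capture product ahead at 76.7 % against 11.5 % for target.

    substrate ⇌ open intermediate (K = 0.00150, k = 6.00 × 10⁻⁵ s⁻¹)
    first nucleophile + open intermediate → target (k = 0.00530 M⁻¹ s⁻¹)
    second nucleophile + open intermediate → other capture product (k = 0.00230 M⁻¹ s⁻¹)
    open intermediate + capture agent → trapped intermediate (k = 1.20 × 10⁻⁵ M⁻¹ s⁻¹)
    first nucleophile + target → over-reaction product (k = 5.30 × 10⁻⁶ M⁻¹ s⁻¹)
    solid first nucleophile ⇌ first nucleophile, rate k6*(cs6 - [first nucleophile]) while solid is left; crystals form when [first nucleophile] > cs6 (solubility = 0.0560 M, k = 4.20 × 10⁻⁴ s⁻¹)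

Beside these stands our 86.6 %. Dissolved first nucleophile in the flask stood at 0.0558 M at 1.00 d and 0.0560 M at 10.0 d, with 60.2 % of the solid's own charge still undissolved. Carrying w to the neighbouring flask with 0.50 M of substrate, where the same equivalents make D 2.00 M, the rule gives a share of 94.2 %, and that flask stood at a share of 94.4 % at 10 d.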